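Take the fast steps as steady and reckon with the nucleophile they leave free.

- theta: electrophile 0.28 M; solid nucleophile 0.950 equiv; scavenger 1.20 equiv; time 40 h
- gamma: electrophile 0.28 M; solid nucleophile 0.950 equiv; scavenger 1.60 equiv; time 40 h

    2 nucleophile → self-condensation product (k1 = 1.69 × 10⁻⁵ M⁻¹ s⁻¹)
    electrophile + nucleophile → acid set free + target (k2 = 2.96 × 10⁻⁴ M⁻¹ s⁻¹)
    solid nucleophile ⇌ nucleophile, rate k3*(cs3 - [nucleophile]) while solid is left; crystals form when [nucleophile] > cs3 (cs3 = 14 mM, k3 = 5.94 × 10⁻⁵ s⁻¹)
    acid set free + scavenger → scavenged by-product (k4 = 0.00280 M⁻¹ s⁻¹)
    nucleophile + acid set free ⇌ idle adduct, settled at all times (K5 = 3.65 M⁻¹)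
    nucleophile + acid set free ⇌ protonated nucleophile, settled at all times (K6 = 180 M⁻¹)

- part of the electrophile that has reacted at the end, theta
- part of the electrophile that has reacted at the end, gamma
- what raising the equivalents of scavenger from its lowest to its highest value here does to the part of the electrophile that has reacted (changes below 5 percentage points count as none) (no change / it rises / it falls)

**What do you follow?** The part of the electrophile charge that is left, which starts at one.

**Does the free nucleophile reach a steady level?** Yes, quickly. The solid feeds it with coefficient 5.94 × 10⁻⁵ s⁻¹, and the electrophile removes it at 8.29 × 10⁻⁵ s⁻¹ at the charge. Together they give a relaxation time of 1.95 h, far shorter than the 40 h run.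

**At what level?** Where feed equals use, which at the charge is 41.7 % of the solubility. Call this part the saturation share: the dissolution coefficient over itself plus the coupling constant times the electrophile present.

**And the acid set free?** In theta its free form has a half-life of 0.20 h by its removal step alone, the other concentrations as charged, far shorter than the run. That acid binds nucleophile. So I expect a small, steady bound pool that takes little further feed. The share contains no scavenger term, so I expect theta and gamma to match.

**Your number?** The electrophile falls pseudo-first-order, with the coupling constant times the share times the solubility: 0.00623 h⁻¹ of what is left. By 40 h that gives 22.1 % reacted in each flask.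

**But the share moves.** Yes. It rises as the electrophile falls, and my constant ignores that. The lag and the bound nucleophile pull the other way, so I commit to this number for a small conversion.

The forecast gives 22.1 % for theta (20.5 % to 24 %), 22.2 % for gamma (20.5 % to 24 %) and no change. Its ground: “The run is limited by how slowly the solid dissolves”.

The simulation gives 22.1 % for theta and 22.2 % for gamma, so no change, with a difference of 0.035 percentage points. With the scavenger step struck out, gamma gives 18.0 %, below the low end of the forecast's range for gamma, so that run falls outside it. In theta at 40.0 h, with 78 % of the electrophile left, the share becomes 47.9 %. That is 0.00671 M of nucleophile, against 0.00664 M in the flask.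

Now read gamma at 6.0 d. The starting constant gives 59.2 % reacted, and the share at the 32 % left gives 0.00969 M of nucleophile. The simulation gives 68.1 % reacted and 0.00956 M of nucleophile.

Its constants belong to no real substance; the flask was simulated.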